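Readings and results are simulated with made-up constants, and the scatter is random.

Late in the gamma run nothing moves: product reads 45% at 0.833 h and 43% at 3.00 h, a gap inside the scatter of 1.5 percentage points. So gamma ends with what was made during the feed and shortly after, and the question is how each dose of partner splits.

| flask | substrate | partner | remark | time |
|---|---|---|---|---|
| eta | 0.20 M | 0.029 M (fed, over 30 min) | run made earlier; the fed solution adds 0.10 times the starting volume |  |
| beta | 0.20 M | 0.056 M (fed, over 30 min) | run made earlier; the fed solution adds 0.10 times the starting volume |  |
| theta | 0.20 M | 0.089 M (fed, over 30 min) | run made earlier; the fed solution adds 0.10 times the starting volume |  |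
| gamma | 0.16 M | 0.10 M (fed, over 30 min) | run made earlier; the fed solution adds 0.10 times the starting volume |  |
| south-east | 0.050 M | 0.100 M (fed, over 30 min) | the fed solution adds 0.10 times the starting volume | 3.0 h |
| south-west | 0.20 M | 0.0600 M (fed, over 60 min) | the fed solution adds 0.10 times the starting volume | 3.0 h |
| north-east | 0.20 M | 0.100 M (fed, over 60 min) | the fed solution adds 0.10 times the starting volume | 3.0 h |
| north-west | 0.10 M | 0.0300 M (fed, over 30 min) | the fed solution adds 0.10 times the starting volume | 3.0 h |
| north | 0.20 M | 0.100 M (fed, over 30 min) | the fed solution adds 0.10 times the starting volume | 3.0 h |
| east | 0.30 M | 0.100 M (fed, over 100 min) | the fed solution adds 0.10 times the starting volume | 3.0 h |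

| run | time / h | product / % | substrate / % |
|---|---|---|---|
| eta | 0.667 | 13 | 87 |
| eta | 1.33 | 13 | 88 |
| eta | 2.00 | 13 | 88 |
| eta | 2.50 | 13 | 89 |
| eta | 3.00 | 14 | 88 |
| beta | 0.667 | 23 | 77 |
| beta | 1.33 | 25 | 78 |
| beta | 2.00 | 25 | 78 |
| beta | 2.50 | 20 | 78 |
| beta | 3.00 | 25 | 78 |
| theta | 0.667 | 36 | 64 |
| theta | 1.33 | 33 | 66 |
| theta | 2.00 | 29 | 67 |
| theta | 2.50 | 36 | 65 |
| theta | 3.00 | 33 | 66 |
| gamma | 0.250 | 19 | 82 |
| gamma | 0.833 | 45 | 55 |
| gamma | 1.33 | 43 | 56 |
| gamma | 2.00 | 44 | 56 |
| gamma | 3.00 | 43 | 57 |

(readings scatter by 1.5 percentage points)

- charges are per starting volume, the dose included; the dosed solution carries all of it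
- the numbers in the tables scatter with a standard deviation of 1.5 points

- the flasks put in order of amount of product, in percent of the substrate charged, best first, at 3.0 h (south-east / south-west / north-east / north-west / north / east)
- the amount of product, in percent of the substrate charged of the flask you put first, at 3.0 h
- the amount of product, in percent of the substrate charged of the flask you put last, at 3.0 h

Take gamma in slow motion. In the first instants a little partner meets a full charge of substrate. In the middle, partner leaves by two exits: into product, and into a loss that spares substrate, since gamma's late substrate and product add up to the charge. After the feed, the readings stand still.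

Gamma's plateau averages 43.8%. That is 0.700 of product per partner charged, or 0.429 lost per product, the inverse of a selectivity factor.

Now our own assumption, which these runs, with substrate from 0.16 M to 0.20 M, barely test: the loss is first order in partner, and the product step goes with the root of substrate times partner. Balancing the feed against both exits gives a rule: loss per product, times one plus itself, equals the load, which is a time multiplied by feed rate over substrate. Gamma's feed of 0.200 M h⁻¹ and midway substrate of 0.125 M give 0.383 h for this time, the waste time. On theta, with midway substrate 0.167 M, the load is 0.408, which gives 33.9% against a last reading of 33%.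

Control changes hands at load 2, where loss equals product. With south-east's feed of 0.200 M h⁻¹ that happens at 0.0383 M of substrate. South-east starts higher than this, at 0.050 M. Its starting load of 1.53 promises 0.0545 M of product, more than the substrate charged. So we take midway substrate as 0.0250 M, half the charge, which is lower than the crossing. The load there is 3.06, giving 0.0431 M of product, or 86.2%.

The forecast orders the flasks south-east > north-east > north > east > south-west > north-west. It gives 62% (50% to 73%) for the first and 22.5% (19.5% to 26%) for the last, holding that "Waste then grows with feed rate and low substrate". Our figure for south-east stands higher than its range.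

The flasks come out south-east > north-east > north > east > south-west > north-west, with 88.9% first and 24.5% last.

    substrate + partner → product, rate k1*[substrate]^0.5*[partner]^0.5 (k = 0.00120 s⁻¹)
    partner → decomposed reagent (k = 0.00220 s⁻¹)

In north-west at 0.271 h, the product step uses partner 4.3 times as fast as the loss does. South-east, whose reckoned load of 3.06 lay above 2, ends with 0.0505 M of decomposed reagent against 0.0404 M of product, both in the final volume, and its partner, charged at twice the substrate, stands at 0% with 11% of the substrate left.

Take the neighbour of north-west charged with 0.040 M of substrate. The same two passes give a starting load of 0.574, a midway substrate of 0.0293 M, a load there of 0.782, and so 49.5%. The neighbour gives 49.8%.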